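The numbers in the tables are calculated for an exercise.

A small charge comes first: 0.12 mol% of radical scavenger, against 2.5 mol% of initiator in beta and theta.

the same everywhere: starting material 0.36 M; radical scavenger 0.12 mol%

| run | reagent | protic impurity | initiator | temperature | remark | time |
|---|---|---|---|---|---|---|
| green | 3 equiv | 0.36 M | 3.5 mol% | 25 °C | run made earlier |  |
| blue | 3 equiv | 0.36 M | 5.5 mol% | 50 °C | run made earlier |  |
| grey | 4.5 equiv | 0.36 M | 2.5 mol% | 25 °C | run made earlier |  |
| beta | 3.00 equiv | 0.360 M | 2.5 mol% |  | at 70 °C until 15 d, from then on at 30 °C | 30 d |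
| theta | 3.00 equiv | 0.360 M | 2.5 mol% |  | at 30 °C throughout | 30 d |

| run | time / d | product / % |
|---|---|---|
| green | 25.0 | 0 |
| green | 80.0 | 0 |
| green | 150 | 0 |
| green | 200 | 1.4 |
| green | 300 | 0 |
| blue | 6.00 | 0 |
| blue | 15.0 | 0 |
| blue | 20.0 | 1.2 |
| blue | 40.0 | 0 |
| blue | 80.0 | 12.4 |
| grey | 60.0 | 0 |
| grey | 120 | 0 |
| grey | 200 | 0 |
| grey | 250 | 0.2 |
| grey | 300 | 0 |

(standard deviation of a reading: 1 percentage point)

- the flask that ends with the higher amount of product, in percent of the starting material charged, or "neither" when 2 percentage points or less lies between them (beta / theta / neither)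
- final product, as a percentage of the starting material charged, in beta
- final product, as a percentage of the starting material charged, in theta

- the numbers in the tables scatter by 1 percentage point (one standard deviation)

Go through the numbers by what an error in each would cost you. Start with the reagent: grey, at 4.5 equiv, reads 0.2% at its highest, inside the scatter of 1 percentage point, so these runs show no gain from more of it. Blue's one clear signal is 12.4% at 80.0 d, after 0% at 40.0 d, so these runs show a long wait, an induction period, and your answer turns on whether that wait ends inside the flask's time. That makes the two loadings and the heat the numbers to know well, while the readings show nothing on the protic impurity, which stands at 0.360 M in beta and theta as in the earlier runs.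

Take the burn share, the fraction of the initiator charge that has to fall apart before its radicals, two from each, have met the scavenger: 2.40% in beta and theta, 1.09% in blue. Beta's share is 2.20 times blue's, so blue's wait, read as 40.0 d to 80.0 d, becomes 88.1 d to 176 d for beta's loading at blue's temperature. By my reckoning, heating to 70 °C has to shorten this by a factor of 5.87 to 11.7 for the wait to end before 15 d. Theta, at 30 °C, needs a larger share than green's 1.71%, and has 30 d, while green, at 25 °C, read 0% at 300 d.

The forecast says beta, with 4.5% in beta and 0% in theta, “so beta should just clear induction before cooling”.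

The flasks give 17.0% in beta and 0% in theta, so beta ends higher, and the forecast's beta is too low.

    reagent + first chain carrier → product + second chain carrier (k = 15000 L mol⁻¹ s⁻¹, Ea = 30.0 kJ mol⁻¹)
    starting material + initiating radical → capped initiator + first chain carrier (k = 43000 L mol⁻¹ s⁻¹, Ea = 25.0 kJ mol⁻¹)
    second chain carrier + radical scavenger → ended chains C (k = 1.20 × 10⁸ L mol⁻¹ s⁻¹, Ea = 18.0 kJ mol⁻¹)
    2 second chain carrier → ended chains B (k = 9.90 × 10⁷ L mol⁻¹ s⁻¹, Ea = 9.00 kJ mol⁻¹)
    initiator → 2 initiating radical (k = 1.10 × 10⁻⁴ h⁻¹, Ea = 123 kJ mol⁻¹)
    starting material + protic impurity → quenched substrate (k = 0.0520 L mol⁻¹ h⁻¹, Ea = 69.0 kJ mol⁻¹)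
    starting material + second chain carrier → by-product + first chain carrier (k = 1.60 × 10⁷ L mol⁻¹ h⁻¹, Ea = 41.0 kJ mol⁻¹)
    2 first chain carrier → ended chains A (k = 1.20 × 10⁸ L mol⁻¹ s⁻¹, Ea = 8.00 kJ mol⁻¹)
    (constants at 70 °C)

At the end beta has lost 3.90% of its initiator, past its burn share, and keeps 0% of scavenger. The initiator's half-life of 260 d at 70 °C puts the wait at 9.20 d. Beta stops at 17.0% and not 97.7% because of the path from starting material and protic impurity to quenched substrate, whose half-life by that path alone at the charged amounts and 70 °C, 1.5 d, is far shorter than that wait.

In the neighbour flask that is beta with 1.5 mol% of initiator, the burn share is 4.00%, which reckons to a wait at 70 °C of 15.5 d, just beyond the cooling at 15 d. That flask ends with 2.6% of its scavenger left and 0.119% of product.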